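## Retrosynthetic overview

1. Target 19 ⇒ acrylic acid 18 (C2–H by asymmetric hydrogenation) ⇒ hydroxy enone 17. The C15–O bond of the 6-oxabicyclo[3.2.1]octanone is closed by intramolecular oxa-Michael addition; this ether bridge is the last ring formed.
2. The propanoic acid comes from an acetyl group (enol triflate, hydroxycarbonylation). The cyclohexane ring (C4–C9 bond) comes from an intramolecular Michael addition onto α-methylene-δ-lactone 13.
3. The lactone C10(=O)–O–C11 bond comes from reduction/lactonization of β-keto aldehyde 11. The C12–C7 bond comes from a Claisen rearrangement of allyl vinyl ether 10 (hydroxymethylene ketone 4 plus Morita–Baylis–Hillman bromide 9).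
4. C17 comes from a new copper-catalysed enantioselective desymmetrizing 1,4-addition of BnOCH2MgCl to dienone 2.
5. Ring order: ring A (from 1) → δ-lactone → cyclohexane → ether bridge.

Atom labels used below: C2 = carbon α to CO2H; C4 = cyclohexane CH bearing the side chain; C5, C6 = ring CH2 between C4 and C7; C7 = ring-fusion CH bonded to the spiro carbon; C8 = ring-fusion CH bonded to the lactone carbonyl C10; C9 = ring CH2 between C8 and C4; C11 = lactone OCH2; C12 = spiro carbon; C13 = ketone carbon; C14, C15 = next two ring A carbons (C15 becomes the ether CH); C16 = ether CH2; C17 = ring A CH bearing C16; C18 = CMe2.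

Assumption: the ligand antipodes named in step 13 and in the fallback to step 2 are taken to be those that give the drawn configurations; the mirror-image ligand is used if a first run shows the opposite sense.

## Route

Step 1
Reactants: 1 4,4-dimethylcyclohex-2-en-1-one
Product: 2 4,4-dimethylcyclohexa-2,5-dien-1-one
Conditions: DDQ, TsOH (cat.), dioxane, 100 °C
Reagents that add atoms: none
Why: Quinone dehydrogenation (hydride abstraction from the dienol) of an enone that cannot aromatize because C4 is quaternary gives the mirror-symmetric cross-conjugated dienone.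

Step 2
Reactants: 2 4,4-dimethylcyclohexa-2,5-dien-1-one
Product: 3 (5S)-5-[(benzyloxy)methyl]-4,4-dimethylcyclohex-2-en-1-one
Conditions: BnOCH2Cl, Mg (activated), THF, −20 °C; then 2, CuBr·SMe2 (5 mol %), 1-[2-(diphenylphosphanyl)ferrocenyl]ethyl(dicyclohexyl)phosphane (Josiphos, 6 mol %; the antipode that gives (5S)-3, as checked in a first run), t-BuOMe, −78 °C; then 1 M HCl
Reagents that add atoms: benzyloxymethylmagnesium chloride, Cl[Mg]COCc1ccccc1 (made in the flask from benzyl chloromethyl ether, ClCOCc1ccccc1, and Mg)
Why: Proposed new method: a monovalent copper–ferrocenyl bisphosphine complex takes up the α-alkoxymethyl group from the Grignard reagent, binds one of the two enantiotopic faces of one enone arm of the dienone and transfers the benzyloxymethyl group through a trivalent copper σ-enolate followed by reductive elimination, so that C17 is set by catalyst-controlled desymmetrization while the second, now more hindered enone is left intact; the closest known reactions are the copper/ferrocenyl-bisphosphine-catalysed asymmetric conjugate addition of simple alkyl Grignard reagents to cyclohexenones, the copper-catalysed desymmetrizing alkylation of 4,4-disubstituted cyclohexadienones with dialkylzincs and the racemic 1,4-addition of stoichiometric alkoxymethylcuprates.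

Step 3
Reactants: 3 (5S)-5-[(benzyloxy)methyl]-4,4-dimethylcyclohex-2-en-1-one
Product: 4 (5R,6Z)-5-[(benzyloxy)methyl]-6-(hydroxymethylidene)-4,4-dimethylcyclohex-2-en-1-one
Conditions: NaH, HCO2Et, EtOH (cat.), THF, 0 °C to rt; then 1 M HCl
Reagents that add atoms: ethyl formate, CCOC=O
Why: Claisen-type formylation at C12, the only enolizable position, is driven by formation of the stabilized sodium enolate of the hydroxymethylene ketone; C17 is untouched (its descriptor changes from S to R only because the CIP priorities change).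

Step 4
Reactants: 5 1-methylcyclopentene
Product: 6 5-oxohexanal
Conditions: O3, CH2Cl2, −78 °C; then Me2S, rt
Reagents that add atoms: ozone, [O-][O+]=O
Why: Ozonolysis with reductive work-up cleaves the trisubstituted ring alkene to the keto aldehyde.

Step 5
Reactants: 6 5-oxohexanal; 7 methyl acrylate
Product: 8 methyl 3-hydroxy-2-methylidene-7-oxooctanoate (racemic)
Conditions: DABCO (1 equiv), excess 7, rt, 4 d
Reagents that add atoms: none
Why: Morita–Baylis–Hillman reaction in which the DABCO–acrylate ammonium enolate attacks the aldehyde, far more electrophilic than the methyl ketone; the racemic carbinol centre is erased in step 6.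

Step 6
Reactants: 8 methyl 3-hydroxy-2-methylidene-7-oxooctanoate
Product: 9 methyl (2Z)-2-(bromomethyl)-7-oxooct-2-enoate
Conditions: PBr3, Et2O, 0 °C
Reagents that add atoms: phosphorus tribromide, BrP(Br)Br
Why: SN2' bromination of the Morita–Baylis–Hillman alcohol with allylic transposition gives the conjugated, thermodynamically preferred (Z)-bromide (alkyl chain cis to CH2Br).

Step 7
Reactants: 4 (5R,6Z)-5-[(benzyloxy)methyl]-6-(hydroxymethylidene)-4,4-dimethylcyclohex-2-en-1-one; 9 methyl (2Z)-2-(bromomethyl)-7-oxooct-2-enoate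
Product: 11 methyl (3S)-3-{(1S,6R)-6-[(benzyloxy)methyl]-1-formyl-5,5-dimethyl-2-oxocyclohex-3-en-1-yl}-2-methylidene-7-oxooctanoate, via allyl vinyl ether 10 (not isolated)
Conditions: K2CO3, acetone, rt; filter, evaporate; then PhMe, 110 °C
Reagents that add atoms: none
Why: O-alkylation of the hydroxymethylene ketone (C-alkylation would have to create a quaternary centre directly) is followed by a Claisen rearrangement through a chair transition state, in which the allyl unit reaches C12 from the face anti to the pseudoaxial benzyloxymethyl group on C17 (sets C12) and the (E)-enol ether together with the alkene geometry inherited from the (Z)-bromide sets C7 relative to C12.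

Step 8
Reactants: 11 methyl (3S)-3-{(1S,6R)-6-[(benzyloxy)methyl]-1-formyl-5,5-dimethyl-2-oxocyclohex-3-en-1-yl}-2-methylidene-7-oxooctanoate
Product: 13 (5S,6S,11R)-11-[(benzyloxy)methyl]-10,10-dimethyl-4-methylidene-5-(4-oxopentyl)-2-oxaspiro[5.5]undec-8-ene-3,7-dione, via hydroxy ester 12 (not isolated)
Conditions: NaBH4 (0.3 equiv), CH2Cl2/MeOH, −78 °C; then CSA (10 mol %), PhMe, 60 °C
Reagents that add atoms: none
Why: Chemoselective 1,2-reduction (borohydride at −78 °C reduces the activated aldehyde much faster than the methyl ketone or the hindered enone) is followed by acid-catalysed lactonization of the neopentyl alcohol onto the acrylate ester, which forms the lactone C–O bond without touching a stereocentre.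

Step 9
Reactants: 13 (5S,6S,11R)-11-[(benzyloxy)methyl]-10,10-dimethyl-4-methylidene-5-(4-oxopentyl)-2-oxaspiro[5.5]undec-8-ene-3,7-dione
Product: 14 (4R,7R,8S,12S,17R)-C4-acetyl spiro lactone enone benzyl ether (cyclohexane ring closed)
Conditions: pyrrolidine (20 mol %), PhCO2H (20 mol %), CH2Cl2, rt
Reagents that add atoms: none
Why: Enamine-mediated intramolecular Michael addition (6-endo-trig on the α-methylene lactone) joins C4 to C9, the acetyl group settles equatorial (trans to the C7 substituent) through enamine–iminium equilibration, and the lactone enol is protonated from the unhindered equatorial direction, which puts the lactone carbonyl axial and gives the cis ring fusion (also the less strained fusion, since C6 stays anti to C17).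

Step 10
Reactants: 14 (4R,7R,8S,12S,17R)-C4-acetyl spiro lactone enone benzyl ether
Product: 15 (4R,7R,8S,12S,17R)-C4-[1-(trifluoromethanesulfonyloxy)ethenyl] spiro lactone enone benzyl ether
Conditions: KN(SiMe3)2, THF, −78 °C; then PhNTf2
Reagents that add atoms: N-phenylbis(trifluoromethanesulfonimide), O=S(=O)(N(c1ccccc1)S(=O)(=O)C(F)(F)F)C(F)(F)F
Why: Kinetic deprotonation at the acetyl CH3 (the ring A enone has no enolizable hydrogen and the lactone α-CH is far less acidic) and O-sulfonylation of the terminal enolate give the enol triflate (enol triflate formation).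

Step 11
Reactants: 15 (4R,7R,8S,12S,17R)-C4-[1-(trifluoromethanesulfonyloxy)ethenyl] spiro lactone enone benzyl ether
Product: 16 (4R,7R,8S,12S,17R)-C4-(1-carboxyethenyl) spiro lactone enone benzyl ether
Conditions: Pd(OAc)2 (5 mol %), dppp (6 mol %), CO (1 atm), KOAc, DMF/H2O, 60 °C
Reagents that add atoms: carbon monoxide, [C-]#[O+]; water, O
Why: Palladium-catalysed hydroxycarbonylation, in which zerovalent palladium inserts into the vinyl C–OTf bond, CO insertion gives the acylpalladium and water releases the 2-substituted acrylic acid; no stereocentre is touched.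

Step 12
Reactants: 16 (4R,7R,8S,12S,17R)-C4-(1-carboxyethenyl) spiro lactone enone benzyl ether
Product: 18 (4R,7R,8S,12S,15R,17R)-2-substituted acrylic acid with the 6-oxabicyclo[3.2.1]octanone closed, via hydroxymethyl enone acid 17 (not isolated)
Conditions: BCl3, CH2Cl2, −78 °C; H2O; then CSA (10 mol %), CH2Cl2, rt
Reagents that add atoms: none
Why: BCl3 cleaves the benzyl ether by chloride attack on the O-complexed benzyl group, and the freed C16 hydroxyl then adds to C15 of the enone under acid catalysis (intramolecular oxa-Michael addition, 5-exo-trig) from the only face it can reach, which fixes C15 as R and closes the ether bridge.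

Step 13
Reactants: 18 (4R,7R,8S,12S,15R,17R)-2-substituted acrylic acid with the 6-oxabicyclo[3.2.1]octanone closed
Product: 19 CNP0152427.2 (2R,4R,7R,8S,12S,15R,17R)
Conditions: Ru(OAc)2[(R)-BINAP] (1 mol %), H2 (100 atm), MeOH, rt
Reagents that add atoms: none
Why: Carboxylate-directed asymmetric hydrogenation of a 2-substituted acrylic acid, in which the chelated acrylate takes up hydrogen on one face under catalyst control and so sets C2 as R, while the saturated ketone, lactone and ether are inert.

## Compound list

1 | 4,4-dimethylcyclohex-2-en-1-one | CC1(C)CCC(=O)C=C1 | starting material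
2 | 4,4-dimethylcyclohexa-2,5-dien-1-one | CC1(C)C=CC(=O)C=C1 | intermediate
3 | (5S)-5-[(benzyloxy)methyl]-4,4-dimethylcyclohex-2-en-1-one | O=C1C=CC(C)(C)[C@@H](COCc2ccccc2)C1 | intermediate
4 | (5R,6Z)-5-[(benzyloxy)methyl]-6-(hydroxymethylidene)-4,4-dimethylcyclohex-2-en-1-one (enol form of the 6-formyl ketone) | O=C1C=CC(C)(C)[C@@H](COCc2ccccc2)/C1=C/O | intermediate
5 | 1-methylcyclopentene | CC1=CCCC1 | starting material
6 | 5-oxohexanal | CC(=O)CCCC=O | intermediate
7 | methyl acrylate | C=CC(=O)OC | starting material
8 | methyl 3-hydroxy-2-methylidene-7-oxooctanoate (racemic) | CC(=O)CCCC(O)C(=C)C(=O)OC | intermediate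
9 | methyl (2Z)-2-(bromomethyl)-7-oxooct-2-enoate | CC(=O)CCC/C=C(\CBr)C(=O)OC | intermediate
10 | allyl vinyl ether: methyl (2E)-2-({[(E)-{(2R)-2-[(benzyloxy)methyl]-3,3-dimethyl-6-oxocyclohex-4-en-1-ylidene}methyl]oxy}methyl)-7-oxooct-2-enoate | O=C1C=CC(C)(C)[C@@H](COCc2ccccc2)/C1=C\OC/C(C(=O)OC)=C\CCCC(C)=O | intermediate
11 | methyl (3S)-3-{(1S,6R)-6-[(benzyloxy)methyl]-1-formyl-5,5-dimethyl-2-oxocyclohex-3-en-1-yl}-2-methylidene-7-oxooctanoate | O=C[C@@]1([C@H](CCCC(C)=O)C(=C)C(=O)OC)C(=O)C=CC(C)(C)[C@H]1COCc1ccccc1 | intermediate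
12 | hydroxy ester: methyl (3S)-3-{(1S,6R)-6-[(benzyloxy)methyl]-1-(hydroxymethyl)-5,5-dimethyl-2-oxocyclohex-3-en-1-yl}-2-methylidene-7-oxooctanoate | OC[C@@]1([C@H](CCCC(C)=O)C(=C)C(=O)OC)C(=O)C=CC(C)(C)[C@H]1COCc1ccccc1 | intermediate
13 | (5S,6S,11R)-11-[(benzyloxy)methyl]-10,10-dimethyl-4-methylidene-5-(4-oxopentyl)-2-oxaspiro[5.5]undec-8-ene-3,7-dione | O=C1OC[C@]2(C(=O)C=CC(C)(C)[C@H]2COCc2ccccc2)[C@H](CCCC(C)=O)C1=C | intermediate
14 | (4R,7R,8S,12S,17R)-acetyl tricycle: ring A = 6-[(benzyloxy)methyl]-5,5-dimethylcyclohex-3-en-2-one whose C1 (= C12) is also C4 of a cis-fused octahydroisochroman-1-one (C4a = C7; C8a = C8; lactone C=O = C10) carrying an acetyl group on its C7 (= C4) | CC(=O)[C@@H]1CC[C@@H]2[C@H](C1)C(=O)OC[C@]21C(=O)C=CC(C)(C)[C@H]1COCc1ccccc1 | intermediate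
15 | (4R,7R,8S,12S,17R)-enol triflate: as 14 with 1-[(trifluoromethanesulfonyl)oxy]ethenyl on C4 in place of acetyl | C=C(OS(=O)(=O)C(F)(F)F)[C@@H]1CC[C@@H]2[C@H](C1)C(=O)OC[C@]21C(=O)C=CC(C)(C)[C@H]1COCc1ccccc1 | intermediate
16 | (4R,7R,8S,12S,17R)-acrylic acid: as 14 with 1-carboxyethenyl on C4 in place of acetyl | C=C(C(=O)O)[C@@H]1CC[C@@H]2[C@H](C1)C(=O)OC[C@]21C(=O)C=CC(C)(C)[C@H]1COCc1ccccc1 | intermediate
17 | (4R,7R,8S,12S,17R)-hydroxymethyl enone acid: as 16 with free CH2OH on C17 | C=C(C(=O)O)[C@@H]1CC[C@@H]2[C@H](C1)C(=O)OC[C@]21C(=O)C=CC(C)(C)[C@H]1CO | intermediate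
18 | (4R,7R,8S,12S,15R,17R)-acrylic acid with closed ether bridge: the target skeleton with 1-carboxyethenyl on C4 | C=C(C(=O)O)[C@@H]1CC[C@@H]2[C@H](C1)C(=O)OC[C@]21C(=O)C[C@H]2OC[C@@H]1C2(C)C | intermediate
19 | CNP0152427.2: (2R)-2-substituted propanoic acid on C4 of the (4R,7R,8S,12S,15R,17R) spiro lactone/6-oxabicyclo[3.2.1]octan-3-one | C[C@@H](C(=O)O)[C@@H]1CC[C@@H]2[C@H](C1)C(=O)OC[C@]21C(=O)C[C@H]2OC[C@@H]1C2(C)C | target

## Step count and risks

Total step count: 13. Longest linear sequence: 10 (steps 1–3 and 7–13; the branch through steps 4–6 is equally long).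

The three steps most likely to fail:

Step 2 (the proposed new desymmetrizing conjugate addition). The α-alkoxymethyl Grignard reagent may transfer poorly or with low enantioselectivity. The fallback uses known chemistry, sets out from 2 and comes back at 3. Rh(acac)(C2H4)2/(R)-BINAP-catalysed 1,4-addition of (E)-2-phenylethenylboronic acid to 2 (dioxane/H2O, 100 °C) gives (5R)-4,4-dimethyl-5-[(E)-2-phenylethenyl]cyclohex-2-en-1-one F1. Ozonolysis of the styryl double bond, which is far more electron-rich than the enone (O3, CH2Cl2/MeOH, −78 °C; Me2S), gives (1S)-2,2-dimethyl-5-oxocyclohex-3-ene-1-carbaldehyde F2. This is reduced at once with NaBH(OAc)3 to (5S)-5-(hydroxymethyl)-4,4-dimethylcyclohex-2-en-1-one F3, which is benzylated under non-basic conditions (benzyl 2,2,2-trichloroacetimidate, TfOH cat.) to 3.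

Step 7 (O-alkylation/Claisen rearrangement). Competing C-alkylation, an unfavourable enol ether geometry or a boat transition state would erode the C7 configuration. The fallback sets out from 4 and 8 and comes back at 11. Alcohol 8 is converted with Boc2O and DMAP (cat.) into methyl 3-[(tert-butoxycarbonyl)oxy]-2-methylidene-7-oxooctanoate F4, and 4 is C-allylated with it under tertiary-amine catalysis (DABCO or a cinchona ether, (DHQD)2PHAL or (DHQ)2PHAL as chosen for the C7 configuration of 11; PhMe, rt; SN2'–SN2' allylic alkylation of a Morita–Baylis–Hillman carbonate). This forms the C12–C7 bond directly, without an O-allyl intermediate, and lets the amine catalyst rather than the enol ether geometry decide C7.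

Step 9 (amine-catalysed ring closure). The secondary amine may be trapped by the α-methylene lactone or the enone, and the ring closure may stall. The fallback sets out from 13 and comes back at 14. The methyl ketone is converted with Me3SiI and (Me3Si)2NH (CH2Cl2, −20 °C to rt) into its thermodynamic silyl enol ether, (5S,6S,11R)-11-[(benzyloxy)methyl]-10,10-dimethyl-4-methylidene-5-{(3Z)-4-[(trimethylsilyl)oxy]pent-3-en-1-yl}-2-oxaspiro[5.5]undec-8-ene-3,7-dione F5. TiCl4 (CH2Cl2, −78 °C) then closes the ring by an intramolecular Mukaiyama–Michael addition, and aqueous work-up protonates the enolate at C8 to give 14.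

Further compounds
F1 | step 2 | (5R)-4,4-dimethyl-5-[(E)-2-phenylethenyl]cyclohex-2-en-1-one | O=C1C=CC(C)(C)[C@@H](/C=C/c2ccccc2)C1
F2 | step 2 | (1S)-2,2-dimethyl-5-oxocyclohex-3-ene-1-carbaldehyde | O=C1C=CC(C)(C)[C@@H](C=O)C1
F3 | step 2 | (5S)-5-(hydroxymethyl)-4,4-dimethylcyclohex-2-en-1-one | O=C1C=CC(C)(C)[C@@H](CO)C1
F4 | step 7 | methyl 3-[(tert-butoxycarbonyl)oxy]-2-methylidene-7-oxooctanoate (racemic) | CC(=O)CCCC(OC(=O)OC(C)(C)C)C(=C)C(=O)OC
F5 | step 9 | (5S,6S,11R)-11-[(benzyloxy)methyl]-10,10-dimethyl-4-methylidene-5-{(3Z)-4-[(trimethylsilyl)oxy]pent-3-en-1-yl}-2-oxaspiro[5.5]undec-8-ene-3,7-dione | O=C1OC[C@]2(C(=O)C=CC(C)(C)[C@H]2COCc2ccccc2)[C@H](CC/C=C(/C)O[Si](C)(C)C)C1=C
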